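A direct plan would mono-benzylate 2',6'-dihydroxy-4'-methoxyacetophenone to A1, condense it with O-benzylisovanillin to the chalcone A2, close ring C with I2 in DMSO to the 5,3'-di-O-benzylflavone A3, lithiate C3 and trap the carbanion with peroxydisulfate to the sulfate A4, and finish by hydrogenolysis and acidification.
Its weakest steps would be:
(a) the sulfooxylation of the C3-lithiated flavone: a C–O bond formation without precedent, run on the most advanced material, through a carbanion that opens to an ynone phenolate and with an oxidant prone to electron transfer;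
(b) the benzyl ether pair: put on by a mono-alkylation that rests only on a hydrogen bond and taken off last by hydrogenolysis beside a labile sulfate and a reducible C2=C3 bond, two operations that add nothing to the skeleton;
(c) the chalcone-to-flavone closure: it would build ring C without the C3 oxygen, so that this oxygen has to be forced in afterwards.

Cuts, in retrosynthetic order: the neopentyl group of a masked sulfate; the C2–C1' bond between ring C and ring B (key step); the O3–S bond; the C3–O bond; last the C2 carbon and the O1–C2 bond of ring C.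
Order of rings: ring A is bought, ring C is closed on it first, and ring B is joined last as a finished arene by C–H zincation and Negishi coupling.
Enabling feature: with the sulfate ester on C3, C2–H is the only C–H of the pyranone ring C. It lies between O1 and the C3–O–SO2 group and is vinylogous to the C4=O that the 5-oxygen chelates, so it is the one acidic, directed site; on ring B the iodine goes para to the methoxy group by ordinary arene substitution.
Why the weak steps do not occur: the C3 oxygen comes from an epoxide isomerisation on the bicyclic chromone and sulfur is put on that hydroxyl at once, so no flavone carbanion and no persulfate are needed. No benzyl ether and no hydrogenolysis appear; the twofold-symmetric acetophenone closes without mono-protection and its second hydroxyl becomes the chelated 5-OH, which is never protected.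

Key step: step 6

Assumption: the target is the free hydrogen sulfate as drawn (achiral); because aryl hydrogen sulfates hydrolyse readily, the sodium salt is treated as the storable form and the acid is set free only in the last step.

Step 1
Reactants: 1 2',6'-dihydroxy-4'-methoxyacetophenone
Product: 3 5-hydroxy-7-methoxy-4H-chromen-4-one, via enaminone 2 (not isolated)
Conditions: Me2NCH(OMe)2 (2.5 equiv), toluene, 85 °C; evaporate; conc. HCl, CH2Cl2, rt
Reagents that add atoms: N,N-dimethylformamide dimethyl acetal, CN(C)C(OC)OC
Why: Condensation of the acetyl CH3 with the amide acetal gives the enaminone, and acid then drives an intramolecular addition–elimination (phenol oxygen onto the β-carbon, loss of dimethylamine) that closes ring C (enaminone route to chromones); the two hydroxyls of 1 are equivalent, so either closure gives the same chromone and the other hydroxyl ends as the chelated 5-OH.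

Step 2
Reactants: 3 5-hydroxy-7-methoxy-4H-chromen-4-one
Product: 5 3,5-dihydroxy-7-methoxy-4H-chromen-4-one, via racemic 2,3-epoxide 4 (not isolated)
Conditions: dimethyldioxirane (0.08 M in acetone, 1.5 equiv), CH2Cl2, 0 °C → rt; evaporate; p-TsOH·H2O (5 mol %), CH2Cl2, rt
Reagents that add atoms: dimethyldioxirane, CC1(C)OO1
Why: Epoxidation of the C2=C3 enol ether bond by the neutral dioxirane, followed by acid-catalysed opening of the oxirane at C2 (cation stabilised by O1) and loss of H-3 (epoxide-to-enol isomerisation), should place the oxygen on C3; the two stereocentres of 4 are lost again in this isomerisation.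

Step 3
Reactants: 6 2,2-dimethylpropan-1-ol (neopentyl alcohol)
Product: 7 2,2-dimethylpropyl chlorosulfate (neopentyl chlorosulfate)
Conditions: SO2Cl2 (1.0 equiv), pyridine (1.0 equiv), Et2O, −78 °C → rt
Reagents that add atoms: sulfuryl chloride, O=S(=O)(Cl)Cl
Why: Chlorosulfation of a primary alcohol with sulfuryl chloride should stop at the alkyl chlorosulfate because the neopentyl carbon resists SN2 attack by chloride.

Step 4
Reactants: 5 3,5-dihydroxy-7-methoxy-4H-chromen-4-one; 7 2,2-dimethylpropyl chlorosulfate
Product: 8 5-hydroxy-7-methoxy-4-oxo-4H-chromen-3-yl 2,2-dimethylpropyl sulfate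
Conditions: NaN(SiMe3)2 (1.05 equiv), THF–DMPU, −78 °C; 7 (1.2 equiv), −78 → 0 °C
Reagents that add atoms: none
Why: O-Sulfonylation of a phenoxide-type anion with an alkyl chlorosulfate (sulfate diester formation) should occur only at O3, since the 3-OH is the more acidic hydroxyl and the 5-OH is held in the six-membered hydrogen bond to C4=O; no other hydroxyl of the target exists yet at this stage.

Step 5
Reactants: 9 2-methoxyphenyl acetate (guaiacol acetate)
Product: 10 5-iodo-2-methoxyphenyl acetate
Conditions: N-iodosuccinimide (1.05 equiv), CF3CO2H (0.3 equiv), MeCN, rt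
Reagents that add atoms: N-iodosuccinimide, O=C1CCC(=O)N1I
Why: Electrophilic aromatic iodination should go para to the methoxy group, the stronger donor, because the acetoxy group activates its own para position far less; this sets the 3-acyloxy-4-methoxyphenyl pattern of ring B.

Step 6
Reactants: 8 5-hydroxy-7-methoxy-4-oxo-4H-chromen-3-yl 2,2-dimethylpropyl sulfate; 10 5-iodo-2-methoxyphenyl acetate
Product: 12 5-[3-{[(2,2-dimethylpropoxy)sulfonyl]oxy}-5-hydroxy-7-methoxy-4-oxo-4H-chromen-2-yl]-2-methoxyphenyl acetate, via C2-chlorozinc species 11 (not isolated)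
Conditions: TMPZnCl·LiCl (TMP = 2,2,6,6-tetramethylpiperidide, 2.3 equiv), THF, 0 → 25 °C; then 10 (1.2 equiv), Pd(OAc)2 (4 mol %), SPhos (2-dicyclohexylphosphino-2',6'-dimethoxybiphenyl, 8 mol %), 25–40 °C; sat. aq NH4Cl
Reagents that add atoms: none
Why: The first equivalent of the zinc amide turns the 5-OH into a zinc phenoxide chelated to C4=O, and this built-in Lewis acid makes ring C pyrylium-like, so the second equivalent removes C2–H, the only C–H left on ring C, which is acidified by O1 and by the C3 sulfate ester whose sulfonyl oxygens hold the amide nearby (directed deprotonative zincation). The covalent C2–Zn bond of 11 should resist the paths open to a lithium or magnesium analogue: loss of the sulfate to a six-membered cyclic alkyne, a 1,3-shift of sulfur from O3 to C2, or opening of the pyranone ring. Zerovalent palladium formed from Pd(OAc)2 and SPhos inserts into the C–I bond of 10, and transmetalation with 11 and reductive elimination then form the C2–C1' bond (Negishi coupling); the closest known reaction type is the C–H zincation of chromones with TMP-zinc bases followed by Negishi arylation to flavones, together with ortho-metalation directed by aryl sulfamates and sulfonates. No ring is closed and no stereocentre is formed; the step joins the finished ring B to the bicyclic AC core. The selectivities needed are C2–H over the ring A hydrogens at C6 and C8, which are far less acidic and out of reach of a zinc amide at 25 °C, and C–I over the C3–O sulfate bond in the oxidative addition, secured by using the iodide at 25–40 °C; the position on ring B is fixed by the iodine set para to the methoxy group in step 5.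

Step 7
Reactants: 12 5-[3-{[(2,2-dimethylpropoxy)sulfonyl]oxy}-5-hydroxy-7-methoxy-4-oxo-4H-chromen-2-yl]-2-methoxyphenyl acetate
Product: 14 sodium 5-hydroxy-2-(3-hydroxy-4-methoxyphenyl)-7-methoxy-4-oxo-4H-chromen-3-yl sulfate (sodium ombuin 3-O-sulfate), via sodium 3'-O-acetylombuin 3-O-sulfate 13 (not isolated)
Conditions: NaN3 (3 equiv), DMF, 70 °C; cool; NH3 (7 M in MeOH), 0 °C → rt; evaporate; C18 (H2O wash to remove azide, then MeOH)
Reagents that add atoms: sodium azide, [Na+].[N-]=[N+]=[N-]
Why: SN2 dealkylation of the sulfate diester by the small azide ion at the neopentyl carbon should unmask the sulfate monoanion, which is inert to the ammonolysis that then removes the aryl acetate; neither acid nor reduction touches the sulfate or the C2=C3 bond.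

Step 8
Reactants: 14 sodium ombuin 3-O-sulfate
Product: 15 5-hydroxy-2-(3-hydroxy-4-methoxyphenyl)-7-methoxy-4-oxo-4H-chromen-3-yl hydrogen sulfate (ombuin 3-O-sulfate)
Conditions: 0.1 M aq HCl (1.0 equiv), 0 °C, 5 min; C18 cartridge (cold H2O wash, MeOH elution); freeze-dry; store at −20 °C
Reagents that add atoms: none
Why: This is a plain exchange of sodium for a proton (salt metathesis); short cold contact with one equivalent of dilute acid and reversed-phase desalting should avoid hydrolysis of the aryl sulfate.

## Compound list
1 | 2',6'-dihydroxy-4'-methoxyacetophenone | CC(=O)c1c(O)cc(OC)cc1O | starting material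
2 | (E)-1-(2,6-dihydroxy-4-methoxyphenyl)-3-(dimethylamino)prop-2-en-1-one (not isolated) | CN(C)/C=C/C(=O)c1c(O)cc(OC)cc1O | intermediate
3 | 5-hydroxy-7-methoxy-4H-chromen-4-one | COc1cc(O)c2c(=O)ccoc2c1 | intermediate
4 | racemic 2,3-epoxy-5-hydroxy-7-methoxychroman-4-one, cis-fused oxirane (not isolated) | COc1cc(O)c2c(c1)O[C@@H]1O[C@@H]1C2=O | intermediate
5 | 3,5-dihydroxy-7-methoxy-4H-chromen-4-one | COc1cc(O)c2c(=O)c(O)coc2c1 | intermediate
6 | 2,2-dimethylpropan-1-ol (neopentyl alcohol) | CC(C)(C)CO | starting material
7 | 2,2-dimethylpropyl chlorosulfate (neopentyl chlorosulfate) | CC(C)(C)COS(=O)(=O)Cl | intermediate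
8 | 5-hydroxy-7-methoxy-4-oxo-4H-chromen-3-yl 2,2-dimethylpropyl sulfate | COc1cc(O)c2c(=O)c(OS(=O)(=O)OCC(C)(C)C)coc2c1 | intermediate
9 | 2-methoxyphenyl acetate (guaiacol acetate) | COc1ccccc1OC(C)=O | starting material
10 | 5-iodo-2-methoxyphenyl acetate | COc1ccc(I)cc1OC(C)=O | intermediate
11 | C2-chlorozinc derivative of 8 as its 5-O-chlorozinc phenoxide (not isolated) | COc1cc(O[Zn]Cl)c2c(=O)c(OS(=O)(=O)OCC(C)(C)C)c([Zn]Cl)oc2c1 | intermediate
12 | 5-[3-{[(2,2-dimethylpropoxy)sulfonyl]oxy}-5-hydroxy-7-methoxy-4-oxo-4H-chromen-2-yl]-2-methoxyphenyl acetate | COc1cc(O)c2c(=O)c(OS(=O)(=O)OCC(C)(C)C)c(-c3ccc(OC)c(OC(C)=O)c3)oc2c1 | intermediate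
13 | sodium 2-[3-(acetyloxy)-4-methoxyphenyl]-5-hydroxy-7-methoxy-4-oxo-4H-chromen-3-yl sulfate (not isolated) | COc1cc(O)c2c(=O)c(OS(=O)(=O)[O-])c(-c3ccc(OC)c(OC(C)=O)c3)oc2c1.[Na+] | intermediate
14 | sodium 5-hydroxy-2-(3-hydroxy-4-methoxyphenyl)-7-methoxy-4-oxo-4H-chromen-3-yl sulfate (sodium ombuin 3-O-sulfate) | COc1cc(O)c2c(=O)c(OS(=O)(=O)[O-])c(-c3ccc(OC)c(O)c3)oc2c1.[Na+] | intermediate
15 | 5-hydroxy-2-(3-hydroxy-4-methoxyphenyl)-7-methoxy-4-oxo-4H-chromen-3-yl hydrogen sulfate (ombuin 3-O-sulfate, achiral) | COc1cc(O)c2c(=O)c(OS(=O)(=O)O)c(-c3ccc(OC)c(O)c3)oc2c1 | target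

Total step count: 8. Longest linear sequence: 6 steps (1, 2, 4, 6, 7, 8).

Steps most likely to fail:

Step 6. The zincation may be incomplete, the zinc amide may attack the sulfate ester at sulfur, or the hindered C2–zinc species may be protonated before it transmetalates. The fallback sets out from 3 and 10 and comes back at 12; it exchanges the order of C2 arylation and C3 oxygenation. Chromone 3 is zincated at C2 with a TMP-zinc amide (TMPZnCl·LiCl) under the conditions that favour C2 in chromones without a C3 substituent, the setting in which this C–H arylation is documented. Negishi coupling with 10 (Pd(OAc)2, SPhos) then gives the flavone 5-(5-hydroxy-7-methoxy-4-oxo-4H-chromen-2-yl)-2-methoxyphenyl acetate F1. Dimethyldioxirane converts F1 into its racemic 2,3-epoxide F2, which catalytic acid isomerises to the flavonol 5-(3,5-dihydroxy-7-methoxy-4-oxo-4H-chromen-2-yl)-2-methoxyphenyl acetate F3. NaN(SiMe3)2 and 7 then sulfonylate the 3-OH of F3 to give 12.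

Step 7. Azide may attack sulfur with loss of the flavonol oxide instead of attacking the neopentyl carbon, or the SN2 step at the neopentyl centre may be too slow. The fallback sets out from 3 and 10 and comes back at 13; it introduces the sulfate late, as the monoester. The flavonol F3, reached from 3 and 10 as described for step 6, is treated with the SO3–pyridine complex in pyridine. Only O3 should react, because O3' is acetylated and the 5-OH is chelated, giving the pyridinium salt of 3'-O-acetylombuin 3-O-sulfate F4. Aqueous NaHCO3 exchanges the cation and gives 13, which is deacetylated with NH3 in MeOH as in step 7.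

Step 2. The dioxirane may oxidise the electron-rich phenolic ring A, or epoxidation of the push–pull C2=C3 bond may be too slow. The fallback sets out from 2 and comes back at 5; it brings in the C3 oxygen through a C3 halide. Enaminone 2 is cyclised with I2 in CHCl3 to 5-hydroxy-3-iodo-7-methoxy-4H-chromen-4-one F5 (iodocyclisation with loss of dimethylamine). Miyaura borylation (B2pin2, PdCl2(dppf), KOAc, dioxane) gives the boronate 5-hydroxy-7-methoxy-3-(4,4,5,5-tetramethyl-1,3,2-dioxaborolan-2-yl)-4H-chromen-4-one F6, and oxidation with H2O2 and NaHCO3 gives 5.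

Further compounds
F1 | step 6 | 5-(5-hydroxy-7-methoxy-4-oxo-4H-chromen-2-yl)-2-methoxyphenyl acetate | COc1cc(O)c2c(=O)cc(-c3ccc(OC)c(OC(C)=O)c3)oc2c1
F2 | step 6 | racemic 2,3-epoxide of F1, cis-fused oxirane | COc1cc(O)c2c(c1)O[C@]1(c3ccc(OC)c(OC(C)=O)c3)O[C@@H]1C2=O
F3 | step 6 | 5-(3,5-dihydroxy-7-methoxy-4-oxo-4H-chromen-2-yl)-2-methoxyphenyl acetate (3'-O-acetylombuin) | COc1cc(O)c2c(=O)c(O)c(-c3ccc(OC)c(OC(C)=O)c3)oc2c1
F4 | step 7 | pyridinium 2-[3-(acetyloxy)-4-methoxyphenyl]-5-hydroxy-7-methoxy-4-oxo-4H-chromen-3-yl sulfate | COc1cc(O)c2c(=O)c(OS(=O)(=O)[O-])c(-c3ccc(OC)c(OC(C)=O)c3)oc2c1.c1cc[nH+]cc1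
F5 | step 2 | 5-hydroxy-3-iodo-7-methoxy-4H-chromen-4-one | COc1cc(O)c2c(=O)c(I)coc2c1
F6 | step 2 | 5-hydroxy-7-methoxy-3-(4,4,5,5-tetramethyl-1,3,2-dioxaborolan-2-yl)-4H-chromen-4-one | COc1cc(O)c2c(=O)c(B3OC(C)(C)C(C)(C)O3)coc2c1
A1 | direct plan | 2'-benzyloxy-6'-hydroxy-4'-methoxyacetophenone | CC(=O)c1c(O)cc(OC)cc1OCc1ccccc1
A2 | direct plan | (E)-1-[2-(benzyloxy)-6-hydroxy-4-methoxyphenyl]-3-[3-(benzyloxy)-4-methoxyphenyl]prop-2-en-1-one | COc1cc(O)c(C(=O)/C=C/c2ccc(OC)c(OCc3ccccc3)c2)c(OCc2ccccc2)c1
A3 | direct plan | 5-(benzyloxy)-2-[3-(benzyloxy)-4-methoxyphenyl]-7-methoxy-4H-chromen-4-one | COc1cc(OCc2ccccc2)c2c(=O)cc(-c3ccc(OC)c(OCc4ccccc4)c3)oc2c1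
A4 | direct plan | tetrabutylammonium 5-(benzyloxy)-2-[3-(benzyloxy)-4-methoxyphenyl]-7-methoxy-4-oxo-4H-chromen-3-yl sulfate | COc1cc(OCc2ccccc2)c2c(=O)c(OS(=O)(=O)[O-])c(-c3ccc(OC)c(OCc4ccccc4)c3)oc2c1.CCCC[N+](CCCC)(CCCC)CCCC
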